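**Retrosynthetic overview**

- Feature: in ring A the acetyl-bearing carbon lies between a hydroxyl-bearing carbon and the methoxy-bearing carbon; the carbon carrying the CH2 bridge to ring B, the second hydroxyl carbon and the methyl carbon complete the ring. An aryne across the acetyl carbon and its hydroxyl neighbour, polarised by the adjacent methoxy group, can take up acetic acid as oxygen on the hydroxyl carbon and acetyl on the acetyl carbon.
- Last disconnections: the six MOM ethers (final step), then the aryl–oxygen and aryl–acetyl bonds of ring A, back to a ring A 2-silylaryl triflate that already carries protected rings B and C with both butanoyl groups.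
- The two ArCH2Ar bonds come from ortho-quinone methides, released from the phenolic Mannich bases of rings C and A, which add to butanoylphloroglucinol (ring B).
- Both Mannich bases derive from the bis-MOM ether of 5-methoxybenzene-1,3-diol by two directed ortho-lithiations (CH2NMe2, then CH3). Ring A is then brominated with NBS and the bromide becomes the silyl triflate by retro-Brook shift and triflation, whereas ring C receives its butanoyl group by a third lithiation.
- No ring is built: the three benzene rings are bought intact and joined in the order C–B, then A–BC.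

Key step: step 13

Remark: rings A and C are taken from 5-methoxybenzene-1,3-diol rather than from a C-methylphloroglucinol, so that the O-methyl and C-methyl groups are placed without regiochemical ambiguity; the target has no stereocentre, so no step sets configuration.

**Route**

Step 1
Reactants: 1 5-methoxybenzene-1,3-diol
Product: 2 1-methoxy-3,5-bis(methoxymethoxy)benzene
Conditions: NaH (2.2 equiv), MOMCl, DMF, 0 °C to rt
Reagents that add atoms: chloromethyl methyl ether, COCCl
Why: Williamson O-alkylation of both phenoxides with the hard electrophile MOMCl gives the bis-acetal ether, whose MOM groups later serve as directing groups.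

Step 2
Reactants: 2 1-methoxy-3,5-bis(methoxymethoxy)benzene; 3 N,N-dimethylmethyleneiminium iodide (Eschenmoser's salt, CH2=NMe2+ I−)
Product: 5 1-[4-methoxy-2,6-bis(methoxymethoxy)phenyl]-N,N-dimethylmethanamine, via aryllithium 4 (not isolated)
Conditions: n-BuLi, THF, 0 °C; then 3, −78 °C to rt
Reagents that add atoms: none
Why: Directed ortho-metalation takes place at the carbon flanked by the two chelating MOM ethers, and the aryllithium is aminomethylated by the iminium salt (Mannich-type addition).

Step 3
Reactants: 5 1-[4-methoxy-2,6-bis(methoxymethoxy)phenyl]-N,N-dimethylmethanamine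
Product: 7 1-[4-methoxy-2,6-bis(methoxymethoxy)-3-methylphenyl]-N,N-dimethylmethanamine, via aryllithium 6 (not isolated)
Conditions: n-BuLi, TMEDA, THF, 0 °C; then MeI (1.05 equiv), −78 °C
Reagents that add atoms: iodomethane, CI
Why: A second directed ortho-metalation at one of the two equivalent carbons between the methoxy group and a MOM ether is followed by SN2 methylation, where at low temperature the aryllithium should outrun N-quaternisation by the single equivalent of MeI.

Step 4
Reactants: 7 1-[4-methoxy-2,6-bis(methoxymethoxy)-3-methylphenyl]-N,N-dimethylmethanamine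
Product: 8 1-[3-bromo-4-methoxy-2,6-bis(methoxymethoxy)-5-methylphenyl]-N,N-dimethylmethanamine
Conditions: CF3CO2H (1.0 equiv), CH2Cl2, −40 °C; then NBS (1.0 equiv), −40 to 0 °C, dark; aq NaHCO3
Reagents that add atoms: N-bromosuccinimide, O=C1CCC(=O)N1Br
Why: Electrophilic aromatic bromination by NBS at the only unsubstituted ring carbon, which is activated by three alkoxy groups, places bromine on the future acetyl carbon of ring A; prior protonation of the amine as its trifluoroacetate keeps nitrogen from being oxidised by NBS, and one equivalent of the buffered acid at low temperature should leave the MOM ethers intact.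

Step 5
Reactants: 8 1-[3-bromo-4-methoxy-2,6-bis(methoxymethoxy)-5-methylphenyl]-N,N-dimethylmethanamine
Product: 9 4-bromo-2-[(dimethylamino)methyl]-5-methoxy-6-methylbenzene-1,3-diol
Conditions: HCl (3 equiv), MeOH, 40 °C; NaHCO3 work-up
Reagents that add atoms: none
Why: Acid-catalysed acetal methanolysis removes both MOM ethers while the protonated benzylic amine stays inert.

Step 6
Reactants: 9 4-bromo-2-[(dimethylamino)methyl]-5-methoxy-6-methylbenzene-1,3-diol
Product: 14 2-[(dimethylamino)methyl]-3-hydroxy-5-methoxy-4-methyl-6-(trimethylsilyl)phenyl trifluoromethanesulfonate, via bis(trimethylsilyl) ether 10 (not isolated), via aryllithium 11 (not isolated), via lithium phenolate 12 (not isolated), via silyl ether triflate 13 (not isolated)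
Conditions: (Me3Si)2NH, THF, 70 °C, evaporate; n-BuLi, THF, −78 °C; Tf2O (1.05 equiv), −78 °C to rt; aq NaHCO3, MeOH, rt
Reagents that add atoms: hexamethyldisilazane, C[Si](C)(C)N[Si](C)(C)C; trifluoromethanesulfonic anhydride, O=S(=O)(OS(=O)(=O)C(F)(F)F)C(F)(F)F
Why: O-silylation, bromine–lithium exchange and a 1,3 oxygen-to-carbon silyl shift (retro-Brook rearrangement) move silicon only from the oxygen next to bromine, so only that phenoxide (on the future aryne carbon next to the bridge carbon) is triflated, and the other aryl silyl ether hydrolyses on work-up.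

Step 7
Reactants: 7 1-[4-methoxy-2,6-bis(methoxymethoxy)-3-methylphenyl]-N,N-dimethylmethanamine; 15 N-methoxy-N-methylbutanamide
Product: 17 1-{3-[(dimethylamino)methyl]-6-methoxy-2,4-bis(methoxymethoxy)-5-methylphenyl}butan-1-one, via aryllithium 16 (not isolated)
Conditions: n-BuLi, TMEDA, THF, 0 °C; then 15, −78 to 0 °C; H2O
Reagents that add atoms: none
Why: Directed ortho-metalation at the last ring hydrogen, between the methoxy group and a MOM ether, is followed by acylation with a Weinreb amide, whose chelated tetrahedral intermediate prevents over-addition, so the butanoyl group ends between the methoxy group and a MOM ether.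

Step 8
Reactants: 17 1-{3-[(dimethylamino)methyl]-6-methoxy-2,4-bis(methoxymethoxy)-5-methylphenyl}butan-1-one
Product: 18 1-{3-[(dimethylamino)methyl]-2,4-dihydroxy-6-methoxy-5-methylphenyl}butan-1-one
Conditions: HCl (3 equiv), MeOH, 40 °C; NaHCO3 work-up
Reagents that add atoms: none
Why: Acid-catalysed acetal methanolysis as in step 5 frees the two phenols of the ring C Mannich base, which cannot self-condense because every ring carbon is substituted.

Step 9
Reactants: 19 phloroglucinol (benzene-1,3,5-triol); 20 butanoyl chloride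
Product: 21 1-(2,4,6-trihydroxyphenyl)butan-1-one
Conditions: AlCl3 (3.5 equiv), PhNO2, 60 °C; aq HCl work-up
Reagents that add atoms: none
Why: Friedel–Crafts acylation of the highly activated triol should stop at monoacylation because the first acyl group deactivates the ring.

Step 10
Reactants: 18 1-{3-[(dimethylamino)methyl]-2,4-dihydroxy-6-methoxy-5-methylphenyl}butan-1-one; 21 1-(2,4,6-trihydroxyphenyl)butan-1-one
Product: 23 1-{3-[(3-butanoyl-2,6-dihydroxy-4-methoxy-5-methylphenyl)methyl]-2,4,6-trihydroxyphenyl}butan-1-one, via ortho-quinone methide 22 (not isolated)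
Conditions: 21 (3 equiv), 1,4-dioxane, 100 °C, N2 stream
Reagents that add atoms: none
Why: Thermal loss of Me2NH from the phenolic Mannich base (retro-Mannich elimination) gives ortho-quinone methide 22, which is trapped by conjugate C-alkylation at a free carbon of ring B, the excess of 21 holding back double alkylation.

Step 11
Reactants: 14 2-[(dimethylamino)methyl]-3-hydroxy-5-methoxy-4-methyl-6-(trimethylsilyl)phenyl trifluoromethanesulfonate; 23 1-{3-[(3-butanoyl-2,6-dihydroxy-4-methoxy-5-methylphenyl)methyl]-2,4,6-trihydroxyphenyl}butan-1-one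
Product: 25 2-[(3-butanoyl-5-{[3-butanoyl-2,6-dihydroxy-4-methoxy-5-methylphenyl]methyl}-2,4,6-trihydroxyphenyl)methyl]-3-hydroxy-5-methoxy-4-methyl-6-(trimethylsilyl)phenyl trifluoromethanesulfonate, via ortho-quinone methide 24 (not isolated)
Conditions: 1,4-dioxane, 100 °C, N2 stream
Reagents that add atoms: none
Why: The same retro-Mannich elimination and conjugate addition joins the bridge carbon of ring A through its CH2 to the single free carbon of ring B, and the silyl triflate should survive because amine and phenol do not activate silicon at this temperature.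

Step 12
Reactants: 25 the hexaphenol trimer of step 11
Product: 26 2-[(3-butanoyl-5-{[3-butanoyl-4-methoxy-2,6-bis(methoxymethoxy)-5-methylphenyl]methyl}-2,4,6-tris(methoxymethoxy)phenyl)methyl]-5-methoxy-3-(methoxymethoxy)-4-methyl-6-(trimethylsilyl)phenyl trifluoromethanesulfonate
Conditions: NaH (6.6 equiv), MOMCl, DMF, 0 °C to rt
Reagents that add atoms: chloromethyl methyl ether, COCCl
Why: Williamson O-alkylation of all six sodium phenoxides, including the hydrogen-bonded ones next to the ketones, should proceed with MOMCl, and no phenoxide sits next to silicon, so no silyl shift can release the aryne early.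

Step 13
Reactants: 26 the hexa-MOM ring A silyl triflate of step 12; 27 acetic acid
Product: 31 1-{3-[(3-butanoyl-5-{[3-butanoyl-4-methoxy-2,6-bis(methoxymethoxy)-5-methylphenyl]methyl}-2,4,6-tris(methoxymethoxy)phenyl)methyl]-2-hydroxy-6-methoxy-4-(methoxymethoxy)-5-methylphenyl}ethan-1-one, via aryne 28 (not isolated), via aryl anion 29 (not isolated), via four-membered alkoxide 30 (not isolated)
Conditions: CsF (4 equiv), AcOH (1.2 equiv), THF, 125 °C, sealed tube
Reagents that add atoms: none
Why: Fluoride attacks silicon on the ring A carbon next to the methoxy group and triflate leaves from the neighbouring carbon (aryne generation from a 2-silylaryl triflate) to give aryne 28, and acetate, formed from AcOH and CsF, adds through oxygen to the aryne carbon remote from the methoxy group, leaving aryl anion 29 on the carbon beside the methoxy group. The anion attacks the neighbouring ester carbonyl to give the strained alkoxide 30, which opens by C–O cleavage to the caesium salt of the ortho-hydroxyaryl ketone, a formal insertion of the aryne into the C–O bond of the acid akin to an anionic ortho-Fries acyl shift. The closest known reaction is the fluoride-mediated addition of carboxylic acids to arynes, 3-methoxyarynes included, which gives ortho-hydroxyaryl ketones. No ring of the target is closed and no stereocentre is formed; the four-membered ring is transient. The selectivity needed is the site of oxygen attack, and the inductively withdrawing methoxy group should secure it by polarising the aryne so that the nucleophile enters at the remote carbon and charge builds on the carbon beside the methoxy group, outweighing the steric bias of the benzylic substituent on the other flank. The acyl shift must also beat protonation of 29, which the high temperature in THF and the small excess of acid favour, and the ketones and MOM ethers are inert to CsF.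

Step 14
Reactants: 31 the hexa-MOM ether of step 13
Product: 32 Agrimol F, 1-{3-[(3-acetyl-2,6-dihydroxy-4-methoxy-5-methylphenyl)methyl]-5-[(3-butanoyl-2,6-dihydroxy-4-methoxy-5-methylphenyl)methyl]-2,4,6-trihydroxyphenyl}butan-1-one
Conditions: HCl (cat.), MeOH, 45 °C
Reagents that add atoms: none
Why: Acid-catalysed acetal methanolysis frees the six phenols, and the aryl ketones, aryl methyl ethers and diarylmethane bridges should tolerate dilute methanolic HCl at this temperature.

**Compound list**

1 | 5-methoxybenzene-1,3-diol | COc1cc(O)cc(O)c1 | starting material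
2 | 1-methoxy-3,5-bis(methoxymethoxy)benzene | COCOc1cc(OC)cc(OCOC)c1 | intermediate
3 | N,N-dimethylmethyleneiminium iodide | C=[N+](C)C.[I-] | starting material
4 | [4-methoxy-2,6-bis(methoxymethoxy)phenyl]lithium | [Li]c1c(OCOC)cc(OC)cc1OCOC | intermediate
5 | 1-[4-methoxy-2,6-bis(methoxymethoxy)phenyl]-N,N-dimethylmethanamine | CN(C)Cc1c(OCOC)cc(OC)cc1OCOC | intermediate
6 | {3-[(dimethylamino)methyl]-6-methoxy-2,4-bis(methoxymethoxy)phenyl}lithium | CN(C)Cc1c(OCOC)c([Li])c(OC)cc1OCOC | intermediate
7 | 1-[4-methoxy-2,6-bis(methoxymethoxy)-3-methylphenyl]-N,N-dimethylmethanamine | CN(C)Cc1c(OCOC)c(C)c(OC)cc1OCOC | intermediate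
8 | 1-[3-bromo-4-methoxy-2,6-bis(methoxymethoxy)-5-methylphenyl]-N,N-dimethylmethanamine | CN(C)Cc1c(OCOC)c(C)c(OC)c(Br)c1OCOC | intermediate
9 | 4-bromo-2-[(dimethylamino)methyl]-5-methoxy-6-methylbenzene-1,3-diol | CN(C)Cc1c(O)c(C)c(OC)c(Br)c1O | intermediate
10 | 1-[3-bromo-4-methoxy-5-methyl-2,6-bis(trimethylsilyloxy)phenyl]-N,N-dimethylmethanamine | CN(C)Cc1c(O[Si](C)(C)C)c(C)c(OC)c(Br)c1O[Si](C)(C)C | intermediate
11 | {3-[(dimethylamino)methyl]-6-methoxy-5-methyl-2,4-bis(trimethylsilyloxy)phenyl}lithium | CN(C)Cc1c(O[Si](C)(C)C)c(C)c(OC)c([Li])c1O[Si](C)(C)C | intermediate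
12 | lithium 2-[(dimethylamino)methyl]-5-methoxy-4-methyl-6-(trimethylsilyl)-3-(trimethylsilyloxy)phenolate | [Li+].CN(C)Cc1c(O[Si](C)(C)C)c(C)c(OC)c([Si](C)(C)C)c1[O-] | intermediate
13 | 2-[(dimethylamino)methyl]-5-methoxy-4-methyl-6-(trimethylsilyl)-3-(trimethylsilyloxy)phenyl trifluoromethanesulfonate | CN(C)Cc1c(O[Si](C)(C)C)c(C)c(OC)c([Si](C)(C)C)c1OS(=O)(=O)C(F)(F)F | intermediate
14 | 2-[(dimethylamino)methyl]-3-hydroxy-5-methoxy-4-methyl-6-(trimethylsilyl)phenyl trifluoromethanesulfonate | CN(C)Cc1c(O)c(C)c(OC)c([Si](C)(C)C)c1OS(=O)(=O)C(F)(F)F | intermediate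
15 | N-methoxy-N-methylbutanamide | CCCC(=O)N(C)OC | starting material
16 | {3-[(dimethylamino)methyl]-6-methoxy-2,4-bis(methoxymethoxy)-5-methylphenyl}lithium | CN(C)Cc1c(OCOC)c(C)c(OC)c([Li])c1OCOC | intermediate
17 | 1-{3-[(dimethylamino)methyl]-6-methoxy-2,4-bis(methoxymethoxy)-5-methylphenyl}butan-1-one | CCCC(=O)c1c(OC)c(C)c(OCOC)c(CN(C)C)c1OCOC | intermediate
18 | 1-{3-[(dimethylamino)methyl]-2,4-dihydroxy-6-methoxy-5-methylphenyl}butan-1-one | CCCC(=O)c1c(OC)c(C)c(O)c(CN(C)C)c1O | intermediate
19 | phloroglucinol | Oc1cc(O)cc(O)c1 | starting material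
20 | butanoyl chloride | CCCC(Cl)=O | starting material
21 | 1-(2,4,6-trihydroxyphenyl)butan-1-one | CCCC(=O)c1c(O)cc(O)cc1O | intermediate
22 | 4-butanoyl-3-hydroxy-5-methoxy-6-methyl-2-methylidenecyclohexa-3,5-dien-1-one | C=C1C(=O)C(C)=C(OC)C(C(=O)CCC)=C1O | intermediate
23 | 1-{3-[(3-butanoyl-2,6-dihydroxy-4-methoxy-5-methylphenyl)methyl]-2,4,6-trihydroxyphenyl}butan-1-one | CCCC(=O)c1c(O)cc(O)c(Cc2c(O)c(C)c(OC)c(C(=O)CCC)c2O)c1O | intermediate
24 | 3-methoxy-4-methyl-6-methylidene-5-oxo-2-(trimethylsilyl)cyclohexa-1,3-dien-1-yl trifluoromethanesulfonate | C=C1C(=O)C(C)=C(OC)C([Si](C)(C)C)=C1OS(=O)(=O)C(F)(F)F | intermediate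
25 | 2-[(3-butanoyl-5-{[3-butanoyl-2,6-dihydroxy-4-methoxy-5-methylphenyl]methyl}-2,4,6-trihydroxyphenyl)methyl]-3-hydroxy-5-methoxy-4-methyl-6-(trimethylsilyl)phenyl trifluoromethanesulfonate | CCCC(=O)c1c(O)c(Cc2c(O)c(C)c(OC)c([Si](C)(C)C)c2OS(=O)(=O)C(F)(F)F)c(O)c(Cc2c(O)c(C)c(OC)c(C(=O)CCC)c2O)c1O | intermediate
26 | 2-[(3-butanoyl-5-{[3-butanoyl-4-methoxy-2,6-bis(methoxymethoxy)-5-methylphenyl]methyl}-2,4,6-tris(methoxymethoxy)phenyl)methyl]-5-methoxy-3-(methoxymethoxy)-4-methyl-6-(trimethylsilyl)phenyl trifluoromethanesulfonate | COc1c(C)c(OCOC)c(Cc2c(OCOC)c(C(=O)CCC)c(OCOC)c(Cc3c(OCOC)c(C)c(OC)c(C(=O)CCC)c3OCOC)c2OCOC)c(OS(=O)(=O)C(F)(F)F)c1[Si](C)(C)C | intermediate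
27 | acetic acid | CC(O)=O | starting material
28 | ring A aryne of the hexa-MOM trimer (triple bond between the former triflate carbon and the former silyl carbon) | COC1=C(C)C(OCOC)=C(Cc2c(OCOC)c(C(=O)CCC)c(OCOC)c(Cc3c(OCOC)c(C)c(OC)c(C(=O)CCC)c3OCOC)c2OCOC)C#C1 | intermediate
29 | caesium aryl anion of ring A (carbanion beside the methoxy carbon, acetoxy on the next carbon) | [Cs+].COc1c(C)c(OCOC)c(Cc2c(OCOC)c(C(=O)CCC)c(OCOC)c(Cc3c(OCOC)c(C)c(OC)c(C(=O)CCC)c3OCOC)c2OCOC)c(OC(C)=O)[c-]1 | intermediate
30 | caesium alkoxide of the four-membered oxygen ring fused to ring A across the two former aryne carbons | [Cs+].COc1c(C)c(OCOC)c(Cc2c(OCOC)c(C(=O)CCC)c(OCOC)c(Cc3c(OCOC)c(C)c(OC)c(C(=O)CCC)c3OCOC)c2OCOC)c2OC(C)([O-])c12 | intermediate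
31 | 1-{3-[(3-butanoyl-5-{[3-butanoyl-4-methoxy-2,6-bis(methoxymethoxy)-5-methylphenyl]methyl}-2,4,6-tris(methoxymethoxy)phenyl)methyl]-2-hydroxy-6-methoxy-4-(methoxymethoxy)-5-methylphenyl}ethan-1-one | COc1c(C)c(OCOC)c(Cc2c(OCOC)c(C(=O)CCC)c(OCOC)c(Cc3c(OCOC)c(C)c(OC)c(C(=O)CCC)c3OCOC)c2OCOC)c(O)c1C(C)=O | intermediate
32 | Agrimol F | CCCC(=O)c1c(O)c(Cc2c(O)c(C)c(OC)c(C(C)=O)c2O)c(O)c(Cc2c(O)c(C)c(OC)c(C(=O)CCC)c2O)c1O | target

**Step count**

Total steps: 14. Longest linear sequence: 10 steps (steps 1–6, then 11–14).

**Steps most likely to fail**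

Step 13. The aryl anion 29 may be protonated before the acyl shift, leaving an aryl acetate. The aryne may also be captured intramolecularly by an ether oxygen of ring B, or the bulk of the benzylic substituent next to the aryne may divert the nucleophile to the carbon beside the methoxy group. The fallback drops the aryne and places the acetyl group by directed metalation; it sets out from compound 7 and comes back to the route at compound 32. Compound 7 is lithiated as in step 7 (n-BuLi, TMEDA, THF, 0 °C) to aryllithium 16 and acylated with N-methoxy-N-methylacetamide to give 1-{3-[(dimethylamino)methyl]-6-methoxy-2,4-bis(methoxymethoxy)-5-methylphenyl}ethan-1-one F1. Methanolic HCl then frees 1-{3-[(dimethylamino)methyl]-2,4-dihydroxy-6-methoxy-5-methylphenyl}ethan-1-one F2. Heating F2 with the rings B–C dimer 23 in 1,4-dioxane at 100 °C should alkylate the free carbon of ring B through the ortho-quinone methide and give 32 directly, without protecting groups.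

Step 11. Amine loss from the triflate-bearing Mannich base 14 may be slow, and reversible bridge formation in the basic medium may let the methylene bridges redistribute among the rings. The fallback reverses the order in which the bridges are made; it sets out from compounds 14 and 21 and comes back at compound 25. Compound 14 is heated with three equivalents of the small, unhindered nucleophile 21 to give 2-[(3-butanoyl-2,4,6-trihydroxyphenyl)methyl]-3-hydroxy-5-methoxy-4-methyl-6-(trimethylsilyl)phenyl trifluoromethanesulfonate F3. F3 is then heated with the acyl-activated Mannich base 18, which loses Me2NH more readily, to reach 25.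

Step 14. Removal of six acetal ethers in acid may be accompanied by acid-induced cleavage or migration of the methylene bridges (retro-Friedel–Crafts at the very electron-rich rings). The fallback replaces the acid-labile ethers by benzyl ethers that are removed under neutral conditions; it sets out from compound 25 and comes back at compound 32. Compound 25 is benzylated (BnBr, NaH, DMF, 0 °C to rt) to 2-{[2,4,6-tris(benzyloxy)-3-butanoyl-5-{[2,6-bis(benzyloxy)-3-butanoyl-4-methoxy-5-methylphenyl]methyl}phenyl]methyl}-3-(benzyloxy)-5-methoxy-4-methyl-6-(trimethylsilyl)phenyl trifluoromethanesulfonate F4. Under the conditions of step 13, F4 should give 1-{3-{[2,4,6-tris(benzyloxy)-3-butanoyl-5-{[2,6-bis(benzyloxy)-3-butanoyl-4-methoxy-5-methylphenyl]methyl}phenyl]methyl}-4-(benzyloxy)-2-hydroxy-6-methoxy-5-methylphenyl}ethan-1-one F5. Hydrogenolysis of F5 (H2, Pd/C, EtOAc, rt, stopped after the uptake expected for six benzyl groups) then gives 32.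

**Further compounds**

F1 | step 13 | 1-{3-[(dimethylamino)methyl]-6-methoxy-2,4-bis(methoxymethoxy)-5-methylphenyl}ethan-1-one | CC(=O)c1c(OC)c(C)c(OCOC)c(CN(C)C)c1OCOC
F2 | step 13 | 1-{3-[(dimethylamino)methyl]-2,4-dihydroxy-6-methoxy-5-methylphenyl}ethan-1-one | CC(=O)c1c(OC)c(C)c(O)c(CN(C)C)c1O
F3 | step 11 | 2-[(3-butanoyl-2,4,6-trihydroxyphenyl)methyl]-3-hydroxy-5-methoxy-4-methyl-6-(trimethylsilyl)phenyl trifluoromethanesulfonate | CCCC(=O)c1c(O)cc(O)c(Cc2c(O)c(C)c(OC)c([Si](C)(C)C)c2OS(=O)(=O)C(F)(F)F)c1O
F4 | step 14 | 2-{[2,4,6-tris(benzyloxy)-3-butanoyl-5-{[2,6-bis(benzyloxy)-3-butanoyl-4-methoxy-5-methylphenyl]methyl}phenyl]methyl}-3-(benzyloxy)-5-methoxy-4-methyl-6-(trimethylsilyl)phenyl trifluoromethanesulfonate | COc1c(C)c(OCc4ccccc4)c(Cc2c(OCc4ccccc4)c(C(=O)CCC)c(OCc4ccccc4)c(Cc3c(OCc4ccccc4)c(C)c(OC)c(C(=O)CCC)c3OCc4ccccc4)c2OCc4ccccc4)c(OS(=O)(=O)C(F)(F)F)c1[Si](C)(C)C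
F5 | step 14 | 1-{3-{[2,4,6-tris(benzyloxy)-3-butanoyl-5-{[2,6-bis(benzyloxy)-3-butanoyl-4-methoxy-5-methylphenyl]methyl}phenyl]methyl}-4-(benzyloxy)-2-hydroxy-6-methoxy-5-methylphenyl}ethan-1-one | COc1c(C)c(OCc4ccccc4)c(Cc2c(OCc4ccccc4)c(C(=O)CCC)c(OCc4ccccc4)c(Cc3c(OCc4ccccc4)c(C)c(OC)c(C(=O)CCC)c3OCc4ccccc4)c2OCc4ccccc4)c(O)c1C(C)=O
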